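**Retrosynthetic overview**
- Aryl–C(=O) bond: the α-aryloxy aryl ketone is unveiled late, by adding 3,4,5-trimethoxyphenylmagnesium bromide to an α-aryloxy Weinreb amide, so the epimerisable ketone never sees base.
- Side chain: Suzuki coupling of an aryl bromide with an (E)-TBSO-propenyl pinacol boronate, done at the amide stage.
- C8–O ether: Mitsunobu inversion of ethyl (S)-lactate with 4-bromo-2,6-dimethoxyphenol gives the (R)-aryloxy centre.
- Stereocentre: a ketoreductase reduces achiral ethyl pyruvate to ethyl (S)-lactate.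
- No ring is formed; both benzene rings are bought.

The target stereocentre is (R) by CIP analysis of the given SMILES (OAr > C=O > CH3 > H).

Assumption: 4-bromo-2,6-dimethoxyphenol, 5-bromo-1,2,3-trimethoxybenzene and the (E)-TBSO-propenyl pinacol boronate are catalogue items, and the ketoreductase is picked from a commercial panel for ≥99% ee (S).

**Step 1**
Reactants: 1 ethyl pyruvate
Product: 2 ethyl (2S)-2-hydroxypropanoate [ethyl (S)-lactate]
Conditions: (S)-selective ketoreductase (KRED), NADP+ (cat.), i-PrOH (10% v/v), KPi buffer pH 6.5, 30 °C; NaCl saturation, MTBE extraction, distillation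
Reagents that add atoms: none
Why: Enzymatic asymmetric ketone reduction in which the Prelog-type ketoreductase delivers hydride from NADPH to the Re face of the activated α-keto ester to set the (S)-carbinol, with isopropanol regenerating the cofactor.

**Step 2**
Reactants: 2 ethyl (S)-lactate; 3 4-bromo-2,6-dimethoxyphenol
Product: 4 ethyl (2R)-2-(4-bromo-2,6-dimethoxyphenoxy)propanoate
Conditions: PPh3, DIAD, THF, 0 °C → rt
Reagents that add atoms: none
Why: Mitsunobu etherification, in which the phenoxide displaces the oxyphosphonium of the small, carbonyl-activated lactate by SN2 with clean inversion, (S) → (R).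

**Step 3**
Reactants: 4 ethyl (2R)-2-(4-bromo-2,6-dimethoxyphenoxy)propanoate
Product: 5 (2R)-2-(4-bromo-2,6-dimethoxyphenoxy)-N-methoxy-N-methylpropanamide
Conditions: AlMe3, MeNHOMe·HCl, CH2Cl2, 0 °C → rt; cold 0.5 M aq. HCl
Reagents that add atoms: N,O-dimethylhydroxylamine hydrochloride, CNOC.Cl
Why: Weinreb aminolysis of the ester by a Lewis-acidic, weakly basic aluminium amide, which leaves the α-aryloxy stereocentre and the aryl bromide untouched.

**Step 4**
Reactants: 5 (2R)-2-(4-bromo-2,6-dimethoxyphenoxy)-N-methoxy-N-methylpropanamide; 6 (E)-2-[3-(tert-butyldimethylsilyloxy)prop-1-en-1-yl]-4,4,5,5-tetramethyl-1,3,2-dioxaborolane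
Product: 7 (2R)-2-{4-[(E)-3-(tert-butyldimethylsilyloxy)prop-1-en-1-yl]-2,6-dimethoxyphenoxy}-N-methoxy-N-methylpropanamide
Conditions: Pd(dppf)Cl2·CH2Cl2 (5 mol %), K2CO3, 1,4-dioxane/H2O (4:1), 85 °C
Reagents that add atoms: none
Why: Suzuki–Miyaura coupling of the unhindered aryl bromide with the alkenyl boronate retains the E geometry, and the amide α-proton is too weakly acidic to epimerise under carbonate.

**Step 5**
Reactants: 7 (2R)-2-{4-[(E)-3-(tert-butyldimethylsilyloxy)prop-1-en-1-yl]-2,6-dimethoxyphenoxy}-N-methoxy-N-methylpropanamide; 8 5-bromo-1,2,3-trimethoxybenzene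
Product: 11 (2R)-2-{4-[(E)-3-(tert-butyldimethylsilyloxy)prop-1-en-1-yl]-2,6-dimethoxyphenoxy}-1-(3,4,5-trimethoxyphenyl)propan-1-one, via 3,4,5-trimethoxyphenylmagnesium bromide 9 (not isolated), via magnesium hemiaminal chelate 10 (not isolated)
Conditions: 8, Mg, I2 (cat.), THF, 50 °C → rt; then 7 (0.6 equiv), THF, −10 → 0 °C; cold dil. aq. HCl to pH 4
Reagents that add atoms: none
Why: Weinreb ketone synthesis, in which the aryl Grignard adds once to give a stable five-membered magnesium chelate that releases the ketone only on mildly acidic quench, so there is no over-addition and no basic contact with the epimerisable α-aryloxy ketone.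

**Step 6**
Reactants: 11 (2R)-2-{4-[(E)-3-(tert-butyldimethylsilyloxy)prop-1-en-1-yl]-2,6-dimethoxyphenoxy}-1-(3,4,5-trimethoxyphenyl)propan-1-one
Product: 12 (2R)-2-{4-[(E)-3-hydroxyprop-1-en-1-yl]-2,6-dimethoxyphenoxy}-1-(3,4,5-trimethoxyphenyl)propan-1-one (target)
Conditions: HF·pyridine, pyridine, THF, 0 °C → rt
Reagents that add atoms: none
Why: Fluoride-mediated desilylation of the primary TBS ether in a pyridine-buffered, non-basic medium frees the allylic alcohol without enolising the α-aryloxy ketone or ionising the cinnamyl alcohol.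

**Compound list**
1 | ethyl pyruvate (ethyl 2-oxopropanoate) | CCOC(=O)C(C)=O | starting material
2 | ethyl (2S)-2-hydroxypropanoate [ethyl (S)-lactate] | CCOC(=O)[C@H](C)O | intermediate
3 | 4-bromo-2,6-dimethoxyphenol | COc1cc(Br)cc(OC)c1O | starting material
4 | ethyl (2R)-2-(4-bromo-2,6-dimethoxyphenoxy)propanoate | CCOC(=O)[C@@H](C)Oc1c(OC)cc(Br)cc1OC | intermediate
5 | (2R)-2-(4-bromo-2,6-dimethoxyphenoxy)-N-methoxy-N-methylpropanamide | CON(C)C(=O)[C@@H](C)Oc1c(OC)cc(Br)cc1OC | intermediate
6 | (E)-2-[3-(tert-butyldimethylsilyloxy)prop-1-en-1-yl]-4,4,5,5-tetramethyl-1,3,2-dioxaborolane | CC(C)(C)[Si](C)(C)OC/C=C/B1OC(C)(C)C(C)(C)O1 | starting material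
7 | (2R)-2-{4-[(E)-3-(tert-butyldimethylsilyloxy)prop-1-en-1-yl]-2,6-dimethoxyphenoxy}-N-methoxy-N-methylpropanamide | CON(C)C(=O)[C@@H](C)Oc1c(OC)cc(/C=C/CO[Si](C)(C)C(C)(C)C)cc1OC | intermediate
8 | 5-bromo-1,2,3-trimethoxybenzene | COc1cc(Br)cc(OC)c1OC | starting material
9 | 3,4,5-trimethoxyphenylmagnesium bromide | COc1cc([Mg]Br)cc(OC)c1OC | intermediate
10 | bromomagnesium alkoxide of the tetrahedral N-methoxy-N-methyl hemiaminal adduct (2R; hemiaminal carbon undefined) | COc1cc(C(O[Mg]Br)(N(C)OC)[C@@H](C)Oc2c(OC)cc(/C=C/CO[Si](C)(C)C(C)(C)C)cc2OC)cc(OC)c1OC | intermediate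
11 | (2R)-2-{4-[(E)-3-(tert-butyldimethylsilyloxy)prop-1-en-1-yl]-2,6-dimethoxyphenoxy}-1-(3,4,5-trimethoxyphenyl)propan-1-one | COc1cc(C(=O)[C@@H](C)Oc2c(OC)cc(/C=C/CO[Si](C)(C)C(C)(C)C)cc2OC)cc(OC)c1OC | intermediate
12 | (2R)-2-{4-[(E)-3-hydroxyprop-1-en-1-yl]-2,6-dimethoxyphenoxy}-1-(3,4,5-trimethoxyphenyl)propan-1-one (CNP0171423.1) | COc1cc(C(=O)[C@@H](C)Oc2c(OC)cc(/C=C/CO)cc2OC)cc(OC)c1OC | target

**Totals**
Total step count: 6. Longest linear sequence: 6 steps (1 → 2 → 4 → 5 → 7 → 11 → 12).

**Three steps most likely to fail**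

Step 1. The ketone is very small, so the enantiomeric excess depends on the enzyme chosen; the keto ester also hydrolyses slowly in buffer, and the product is water-miscible and volatile. The fallback sets out from 1. It is hydrolysed on purpose (pH-stat, aq. NaOH, pH 8, 20 °C) to pyruvic acid F1, which is present as its sodium salt. This is reduced with L-lactate dehydrogenase (an NADH-dependent oxidoreductase; NADH recycled with sodium formate and formate dehydrogenase, pH 7, 30 °C) to (S)-lactic acid F2, which this enzyme class gives essentially enantiopure. After acidification and removal of water, Fischer esterification (EtOH, cat. H2SO4, toluene azeotrope) comes back to the route at 2.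

Step 2. The phenol carries two ortho methoxy groups, so the Mitsunobu reaction may be slow and give hydrazide by-products. The fallback sets out from 2. Tf2O and 2,6-lutidine in CH2Cl2 at −78 °C give ethyl (2S)-2-{[(trifluoromethyl)sulfonyl]oxy}propanoate F3 with retention, since only the O–S bond is formed. SN2 displacement by the phenoxide of 3 (K2CO3, MeCN, −20 °C → rt) then inverts the centre and comes back to the route at 4.

Step 5. The Grignard reagent may enolise the α-aryloxy amide instead of adding, which would lower the yield and erode the ee. The fallback sets out from 7. LiAlH4 in THF at −78 °C reduces the Weinreb amide to (2R)-2-{4-[(E)-3-(tert-butyldimethylsilyloxy)prop-1-en-1-yl]-2,6-dimethoxyphenoxy}propanal F4, which is used at once. The far faster addition of 9 to the aldehyde at −78 °C gives (2R)-2-{4-[(E)-3-(tert-butyldimethylsilyloxy)prop-1-en-1-yl]-2,6-dimethoxyphenoxy}-1-(3,4,5-trimethoxyphenyl)propan-1-ol F5 as a mixture of C1 epimers. Oxidation with Dess–Martin periodinane and NaHCO3 in CH2Cl2 removes the new carbinol centre and comes back to the route at 11.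

**Further compounds**
F1 | step 1 | pyruvic acid (handled as sodium pyruvate in buffer) | CC(=O)C(=O)O
F2 | step 1 | (2S)-2-hydroxypropanoic acid [(S)-lactic acid] | C[C@H](O)C(=O)O
F3 | step 2 | ethyl (2S)-2-{[(trifluoromethyl)sulfonyl]oxy}propanoate | CCOC(=O)[C@H](C)OS(=O)(=O)C(F)(F)F
F4 | step 5 | (2R)-2-{4-[(E)-3-(tert-butyldimethylsilyloxy)prop-1-en-1-yl]-2,6-dimethoxyphenoxy}propanal | O=C[C@@H](C)Oc1c(OC)cc(/C=C/CO[Si](C)(C)C(C)(C)C)cc1OC
F5 | step 5 | (2R)-2-{4-[(E)-3-(tert-butyldimethylsilyloxy)prop-1-en-1-yl]-2,6-dimethoxyphenoxy}-1-(3,4,5-trimethoxyphenyl)propan-1-ol (C1 epimer mixture) | COc1cc(C(O)[C@@H](C)Oc2c(OC)cc(/C=C/CO[Si](C)(C)C(C)(C)C)cc2OC)cc(OC)c1OC
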